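Ring C is cut at O1–C2 and C3–C4. The C2(aryl)–C3 unit is then 4-methoxystyrene, while O1, C8a, C4a and C4 form a ring A ortho-quinone methide whose methide carbon C4 later becomes the ketone. A single chiral-acid-catalysed three-component oxa-(4+2) reaction of a salicylaldehyde, trimethyl orthoformate and the styrene should make both bonds, close ring C and set C2 as S. Its precursor is a salicylaldehyde with the prenyl group beside the free phenol, the methoxy group para to the formyl group and a triisopropylsilyl ether on the second ortho oxygen, so that only one oxygen can close the ring. Hydrolysis at C4, oxidation and desilylation complete the flavanone.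

Key step: step 4

Assumption: the sense of induction of the chiral phosphoric acid cannot be predicted with certainty. The catalyst enantiomer is chosen by a trial run to deliver the 2S series. Prenyl means 3-methylbut-2-en-1-yl throughout.

Step 1
Reactants: 1 5-methoxyresorcinol
Product: 2 3-methoxy-5-(triisopropylsilyloxy)phenol
Conditions: TIPSCl (0.6 equiv), imidazole, DMF, 0 °C to 20 °C
Reagents that add atoms: triisopropylsilyl chloride, CC(C)[Si](Cl)(C(C)C)C(C)C
Why: Imidazole-mediated O-silylation of a symmetric diol, so the only question is mono against double silylation, which the deficit of silyl chloride and the bulk of the group should push towards the mono ether, with unreacted 1 recovered by extraction.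

Step 2
Reactants: 2 3-methoxy-5-(triisopropylsilyloxy)phenol; 3 prenyl bromide
Product: 4 3-methoxy-2-prenyl-5-(triisopropylsilyloxy)phenol
Conditions: NaH (1.05 equiv), toluene, 0 °C; then 3 (1.1 equiv), 20 °C
Reagents that add atoms: none
Why: Ortho-C-alkylation of a sodium phenoxide in a non-polar solvent, where the tight ion pair steers the allylic bromide to an ortho carbon by SN2 attack instead of to oxygen; the ortho carbon beside the small methoxy group should react because the triisopropylsilyl group shields the other ortho carbon and the para carbon.

Step 3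
Reactants: 4 3-methoxy-2-prenyl-5-(triisopropylsilyloxy)phenol
Product: 6 2-hydroxy-4-methoxy-3-prenyl-6-(triisopropylsilyloxy)benzaldehyde, via benzylic alcohol 5 (not isolated)
Conditions: MgCl2 (2 equiv), Et3N (4 equiv), paraformaldehyde (6 equiv), THF, reflux; dilute aqueous acid work-up
Reagents that add atoms: paraformaldehyde (as formaldehyde), C=O
Why: Casnati–Skattebøl magnesium-mediated ortho-formylation, in which the chloromagnesium phenoxide delivers formaldehyde to the only free ortho carbon to give benzylic alcohol 5, which a second equivalent of formaldehyde oxidises by hydride transfer; the basic medium leaves the silyl ether and the prenyl group untouched.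

Step 4
Reactants: 6 2-hydroxy-4-methoxy-3-prenyl-6-(triisopropylsilyloxy)benzaldehyde; 7 trimethyl orthoformate; 8 4-methoxystyrene
Product: 11 (2S)-4,7,4'-trimethoxy-8-prenyl-5-(triisopropylsilyloxy)flavan (C4 epimers), via dimethyl acetal 9 (not isolated), via ortho-quinone methide 10 (not isolated)
Conditions: 7 (3 equiv), 3,3'-bis(2,4,6-triisopropylphenyl)-1,1'-binaphthyl-2,2'-diyl hydrogen phosphate (TRIP, 10 mol %, using the enantiomer that gives 2S), toluene, 20 °C; then 8 (2 equiv), 5 Å MS, −30 °C; Et3N quench
Reagents that add atoms: none
Why: Proposed new method: acid-catalysed exchange with the orthoformate gives acetal 9, which the chiral phosphoric acid ionises with loss of methanol to the O-protonated 4-methoxy ortho-quinone methide 10, held as a hydrogen-bonded ion pair with the chiral phosphate; the CH2 terminus of styrene 8 then adds to the methide carbon (C3–C4) and the resulting 4-methoxybenzylic cation is captured by the C8a oxygen (O1–C2). The closest known reactions are the racemic acid-promoted three-component synthesis of 4-alkoxyflavans from salicylaldehydes, orthoformates and styrenes, and chiral phosphoric acid catalysed inverse-electron-demand oxa-(4+2) cycloadditions of other ortho-quinone methides with electron-rich styrenes. Ring C closes as a six-membered ring by a stepwise, strongly asynchronous hetero-Diels–Alder reaction, the last event being a formal 6-exo-trig capture of the benzylic cation by the phenolic oxygen. C2 is set in that C–O bond formation: the phosphate binds the phenol O–H and pairs with the cation, so the 3,3'-aryl walls of the catalyst should leave one face of the cation open, and the catalyst antipode is chosen to give 2S; C4 forms without control and is removed in step 6. The step needs regioselectivity (oxygen to the benzylic carbon), which the polarity of the styrene secures, and chemoselectivity over the prenyl alkene, which the much higher nucleophilicity of 4-methoxystyrene secures. The weak acid and low temperature should keep the free phenol from adding to the neighbouring prenyl group, and the silyl ether blocks the second phenolic oxygen so that only the 8-prenyl ring isomer can form.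

Step 5
Reactants: 11 (2S)-4,7,4'-trimethoxy-8-prenyl-5-(triisopropylsilyloxy)flavan (C4 epimers)
Product: 12 (2S)-7-methoxy-2-(4-methoxyphenyl)-8-prenyl-5-(triisopropylsilyloxy)chroman-4-ol (C4 epimers)
Conditions: pyridinium p-toluenesulfonate (10 mol %), THF/H2O 4:1, 20 °C
Reagents that add atoms: water, O
Why: SN1 solvolysis of a benzylic methyl ether, in which the C4 cation is stabilised by O1, the C5 silyloxy and the C7 methoxy groups and is trapped by the large excess of water, while the far less easily ionised C2–O1 bond and the silyl ether stay intact, so C2 keeps its configuration.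

Step 6
Reactants: 12 (2S)-7-methoxy-2-(4-methoxyphenyl)-8-prenyl-5-(triisopropylsilyloxy)chroman-4-ol (C4 epimers)
Product: 13 (2S)-7-methoxy-2-(4-methoxyphenyl)-8-prenyl-5-(triisopropylsilyloxy)chroman-4-one
Conditions: Dess–Martin periodinane (1.3 equiv), pyridine, CH2Cl2, 0 °C to 20 °C
Reagents that add atoms: none
Why: Dess–Martin oxidation of a secondary benzylic alcohol under buffered, non-basic conditions converts both C4 epimers into one ketone without retro-oxa-Michael ring opening, so C2 is not touched, and the prenyl alkene is inert to the periodinane.

Step 7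
Reactants: 13 (2S)-7-methoxy-2-(4-methoxyphenyl)-8-prenyl-5-(triisopropylsilyloxy)chroman-4-one
Product: 14 Flowerine, (2S)-5-hydroxy-7-methoxy-2-(4-methoxyphenyl)-8-prenylchroman-4-one
Conditions: tetrabutylammonium fluoride (1.2 equiv), AcOH (1.2 equiv), THF, 0 °C
Reagents that add atoms: none
Why: Fluoride-induced cleavage of an aryl silyl ether, driven by the strong Si–F bond; buffering with acetic acid keeps the medium near neutral so that the flavanone should not open to the chalcone and C2 is preserved.

Compound list
1 | 5-methoxyresorcinol (5-methoxybenzene-1,3-diol) | COc1cc(O)cc(O)c1 | starting material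
2 | 3-methoxy-5-(triisopropylsilyloxy)phenol | COc1cc(O)cc(O[Si](C(C)C)(C(C)C)C(C)C)c1 | intermediate
3 | prenyl bromide (1-bromo-3-methylbut-2-ene) | CC(C)=CCBr | starting material
4 | 3-methoxy-2-prenyl-5-(triisopropylsilyloxy)phenol | COc1cc(O[Si](C(C)C)(C(C)C)C(C)C)cc(O)c1CC=C(C)C | intermediate
5 | 2-(hydroxymethyl)-5-methoxy-6-prenyl-3-(triisopropylsilyloxy)phenol (present as its magnesium phenoxide, not isolated) | COc1cc(O[Si](C(C)C)(C(C)C)C(C)C)c(CO)c(O)c1CC=C(C)C | intermediate
6 | 2-hydroxy-4-methoxy-3-prenyl-6-(triisopropylsilyloxy)benzaldehyde | COc1cc(O[Si](C(C)C)(C(C)C)C(C)C)c(C=O)c(O)c1CC=C(C)C | intermediate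
7 | trimethyl orthoformate | COC(OC)OC | starting material
8 | 4-methoxystyrene | C=Cc1ccc(OC)cc1 | starting material
9 | 2-(dimethoxymethyl)-5-methoxy-6-prenyl-3-(triisopropylsilyloxy)phenol (not isolated) | COc1cc(O[Si](C(C)C)(C(C)C)C(C)C)c(C(OC)OC)c(O)c1CC=C(C)C | intermediate
10 | 3-methoxy-6-(methoxymethylidene)-2-prenyl-5-(triisopropylsilyloxy)cyclohexa-2,4-dien-1-one (present as its O-protonated ion pair with the catalyst anion, not isolated) | COC=C1C(=O)C(CC=C(C)C)=C(OC)C=C1O[Si](C(C)C)(C(C)C)C(C)C | intermediate
11 | (2S)-4,7,4'-trimethoxy-8-prenyl-5-(triisopropylsilyloxy)flavan, both C4 epimers | COc1ccc([C@@H]2CC(OC)c3c(O[Si](C(C)C)(C(C)C)C(C)C)cc(OC)c(CC=C(C)C)c3O2)cc1 | intermediate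
12 | (2S)-7-methoxy-2-(4-methoxyphenyl)-8-prenyl-5-(triisopropylsilyloxy)chroman-4-ol, both C4 epimers | COc1ccc([C@@H]2CC(O)c3c(O[Si](C(C)C)(C(C)C)C(C)C)cc(OC)c(CC=C(C)C)c3O2)cc1 | intermediate
13 | (2S)-7-methoxy-2-(4-methoxyphenyl)-8-prenyl-5-(triisopropylsilyloxy)chroman-4-one | COc1ccc([C@@H]2CC(=O)c3c(O[Si](C(C)C)(C(C)C)C(C)C)cc(OC)c(CC=C(C)C)c3O2)cc1 | intermediate
14 | Flowerine, (2S)-5-hydroxy-7-methoxy-2-(4-methoxyphenyl)-8-(3-methylbut-2-en-1-yl)chroman-4-one | COc1ccc([C@@H]2CC(=O)c3c(O)cc(OC)c(CC=C(C)C)c3O2)cc1 | target

Total step count: 7. Longest linear sequence: 7 steps, from 5-methoxyresorcinol 1 to Flowerine 14.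

Steps most likely to fail

Step 4 (labelled step). Several processes may go wrong:
- Facial discrimination in the ring closure may be poor, or the two C4 epimers may form with opposite sense at C2, so the enantiomeric purity is lost once C4 is oxidised.
- The free phenol may add to the prenyl alkene under acid.
- The product may ionise again at C4 and then eliminate or take up a second styrene.
- The styrene may oligomerise by a cationic path.

Fallback, known chemistry: the fallback sets out from aldehyde 6. The same three-component condensation is run with an achiral acid (diphenyl phosphate, toluene, 0 °C), which is the known racemic acid-promoted flavan synthesis, and should give racemic 4,7,4'-trimethoxy-8-prenyl-5-(triisopropylsilyloxy)flavan F1. The conditions of steps 5 and 6 then give racemic 7-methoxy-2-(4-methoxyphenyl)-8-prenyl-5-(triisopropylsilyloxy)chroman-4-ol F2 and racemic 7-methoxy-2-(4-methoxyphenyl)-8-prenyl-5-(triisopropylsilyloxy)chroman-4-one F3. F3 has a single stereocentre and is resolved by preparative chromatography on a chiral stationary phase (amylose tris(3,5-dimethylphenylcarbamate)). The 2S enantiomer is compound 13, where the route is rejoined, and the (2R)-7-methoxy-2-(4-methoxyphenyl)-8-prenyl-5-(triisopropylsilyloxy)chroman-4-one F4 is set aside.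

Step 5. The C4 cation may lose a proton to give the flav-3-ene instead of taking up water, and prolonged acid contact may open the C2–O1 bond reversibly and erode the configuration at C2. Fallback: the fallback sets out from 11 and avoids acid solvolysis. Oxidative cleavage of the benzylic methyl ether with DDQ in CH2Cl2/pH 7 buffer at 0 °C (hydride abstraction at C4, addition of water, loss of methanol from the hemiacetal) should give the ketone directly. It comes back to the route at 13, bypassing 12, and makes no new compound (F0).

Step 2. O-alkylation, alkylation at the para carbon and double alkylation may compete with the wanted ortho-C-alkylation. Fallback: the fallback sets out from 2. O-allylation with tert-butyl 2-methylbut-3-en-2-yl carbonate under Pd(PPh3)4 catalysis (zerovalent palladium, THF, 0 °C) should give the tertiary allyl ether triisopropyl[3-methoxy-5-(2-methylbut-3-en-2-yloxy)phenoxy]silane F5. An aromatic Claisen rearrangement (toluene or N,N-diethylaniline, heat) then moves the allyl unit to the ortho carbon beside the methoxy group as a normal prenyl group. This returns to the route at 4, with carbon–carbon bond formation now intramolecular.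

Further compounds
F1 | step 4 | racemic 4,7,4'-trimethoxy-8-prenyl-5-(triisopropylsilyloxy)flavan (C4 epimers) | COc1ccc(C2CC(OC)c3c(O[Si](C(C)C)(C(C)C)C(C)C)cc(OC)c(CC=C(C)C)c3O2)cc1
F2 | step 4 | racemic 7-methoxy-2-(4-methoxyphenyl)-8-prenyl-5-(triisopropylsilyloxy)chroman-4-ol (C4 epimers) | COc1ccc(C2CC(O)c3c(O[Si](C(C)C)(C(C)C)C(C)C)cc(OC)c(CC=C(C)C)c3O2)cc1
F3 | step 4 | racemic 7-methoxy-2-(4-methoxyphenyl)-8-prenyl-5-(triisopropylsilyloxy)chroman-4-one | COc1ccc(C2CC(=O)c3c(O[Si](C(C)C)(C(C)C)C(C)C)cc(OC)c(CC=C(C)C)c3O2)cc1
F4 | step 4 | (2R)-7-methoxy-2-(4-methoxyphenyl)-8-prenyl-5-(triisopropylsilyloxy)chroman-4-one | COc1ccc([C@H]2CC(=O)c3c(O[Si](C(C)C)(C(C)C)C(C)C)cc(OC)c(CC=C(C)C)c3O2)cc1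
F0 | step 5 | none | none
F5 | step 2 | triisopropyl[3-methoxy-5-(2-methylbut-3-en-2-yloxy)phenoxy]silane | COc1cc(OC(C)(C)C=C)cc(O[Si](C(C)C)(C(C)C)C(C)C)c1
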